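**Retrosynthetic overview**

1. 18 ⇐ 17 (enol acylation of the aldehyde) ⇐ 16 (double ozonolysis) ⇐ tricyclic enone 14, by conjugate allylation at C2 and alkylation at C3, both on the exo face of the closed cage.
2. Key disconnection, ring A (pyran): O–C11 and C11–C5 are both cut, so 14 ⇐ bicyclic hydroxy enone 11 + formaldehyde, joined in a (5+1) annulation (Mannich α′-methylenation, then oxa-Michael closure in the same flask).
3. What makes it possible: C11 lies between the ring A oxygen and C5, the α′-carbon of the ring C ketone C4 (a β-alkoxy ketone, i.e. a formaldehyde retron); in the enone C2=C3–C4(=O) of 11 only C5 can enolise (C1 is quaternary, C6 a bridgehead), and the tertiary C12 hydroxyl on C7 of ring B is held cis to C5.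
4. 11 ⇐ bicyclo[4.3.1]decanone 9 ⇐ ring C closed by intramolecular enolate alkylation (C5–C6), C10 carbonyl then removed (Wolff–Kishner) ⇐ reductive alkylation of (R)-carvone 1 (ring B, C7) with the C4 iodide 2.
5. Ring order: B (from carvone) → C (step 5) → A (step 10). Numbering: bicyclo[4.3.1]decane core, C1 = methyl-bearing bridgehead, C2–C5 four-carbon bridge, C6 bridgehead, C7–C9, C10 one-carbon bridge, C11 = OCH2, C12 = OCMe2.

Key step: step 10

Assumption (chemistry): the cis ring A/ring C fusion at C5 is taken as both the kinetic (exo protonation) and the thermodynamic result, because only this epimer keeps rings A and B and the seven-membered ring chair-like.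
Assumption (supply): iodide 2 is bought (or made in one step from the commercial alcohol); its carbinol centre is erased in step 7.

**Route**

Step 1
Reactants: 1 (R)-(−)-carvone; 2 (S)-4-(2-iodoethyl)-2,2-dimethyl-1,3-dioxolane
Product: 3 (2R,5R)-2-{2-[(4S)-2,2-dimethyl-1,3-dioxolan-4-yl]ethyl}-2-methyl-5-(prop-1-en-2-yl)cyclohexan-1-one
Conditions: Li, NH3(l), t-BuOH (1 equiv), THF, −78 °C; then 2, −78 → −33 °C; NH4Cl
Reagents that add atoms: none
Why: Birch-type reduction of the enone gives the regiodefined lithium enolate, and its alkylation by axial attack on the half-chair with equatorial isopropenyl should place the new chain cis to the isopropenyl group (reductive alkylation of an enone).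

Step 2
Reactants: 3
Product: 4 (2R,5R)-2-[(3S)-3,4-dihydroxybutyl]-2-methyl-5-(prop-1-en-2-yl)cyclohexan-1-one
Conditions: AcOH/H2O (4:1), 40 °C
Reagents that add atoms: none
Why: Acid-catalysed acetal hydrolysis frees the 1,2-diol and leaves the ketone, the isopropenyl group and all stereocentres untouched.

Step 3
Reactants: 4
Product: 5 (2R,5R)-2-[(3S)-3-hydroxy-4-(tosyloxy)butyl]-2-methyl-5-(prop-1-en-2-yl)cyclohexan-1-one
Conditions: TsCl, pyridine, CH2Cl2, 0 °C
Reagents that add atoms: 4-methylbenzenesulfonyl chloride, Cc1ccc(cc1)S(Cl)(=O)=O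
Why: Sulfonylation of a 1,2-diol should occur selectively at the less hindered primary hydroxyl (selective tosylation).

Step 4
Reactants: 5
Product: 6 (2R,5R)-2-methyl-5-(prop-1-en-2-yl)-2-[(3S)-4-(tosyloxy)-3-(triethylsilyloxy)butyl]cyclohexan-1-one
Conditions: Et3SiOTf, 2,6-lutidine, CH2Cl2, −78 °C
Reagents that add atoms: triethylsilyl trifluoromethanesulfonate, CC[Si](CC)(CC)OS(=O)(=O)C(F)(F)F
Why: Silyl ether protection of the secondary alcohol prevents epoxide formation in the following basic step.

Step 5
Reactants: 6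
Product: 7 (1R,4S,6R,7R)-1-methyl-7-(prop-1-en-2-yl)-4-(triethylsilyloxy)bicyclo[4.3.1]decan-10-one
Conditions: KN(SiMe3)2, THF (high dilution), −78 → 23 °C
Reagents that add atoms: none
Why: The ketone can enolise only at its α′-methylene, and intramolecular SN2 alkylation by the primary tosylate (7-(enolendo)-exo-tet, α,α′-annulation) closes ring C; the tether on the quaternary carbon reaches only its own face, which fixes C6 with the bridge cis to the C7 isopropenyl group.

Step 6
Reactants: 7
Product: 8 (1R,4S,6R,7R)-1-methyl-7-(prop-1-en-2-yl)bicyclo[4.3.1]decan-4-ol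
Conditions: N2H4·H2O, KOH, diethylene glycol, 130 → 200 °C (argon); then 1 M HCl, THF, 23 °C
Reagents that add atoms: none
Why: Wolff–Kishner reduction (Huang–Minlon procedure) removes the non-enolisable C10 carbonyl that served as activating group, the silyl ether is cleaved by the alkali and the acidic work-up, and no stereocentre is at risk.

Step 7
Reactants: 8
Product: 9 (1R,6R,7R)-1-methyl-7-(prop-1-en-2-yl)bicyclo[4.3.1]decan-4-one
Conditions: (n-Pr4N)RuO4 (cat.), N-methylmorpholine N-oxide, 4 Å MS, CH2Cl2, 23 °C
Reagents that add atoms: none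
Why: Perruthenate-catalysed oxidation of the secondary alcohol gives the C4 ketone and erases the auxiliary carbinol stereocentre.

Step 8
Reactants: 9
Product: 10 (1R,6R,7R)-7-(2-hydroxypropan-2-yl)-1-methylbicyclo[4.3.1]decan-4-one
Conditions: Mn(dpm)3 (cat., dpm = 2,2,6,6-tetramethylheptane-3,5-dionate), PhSiH3, O2 (1 atm), i-PrOH, 0 °C; then P(OEt)3
Reagents that add atoms: dioxygen, O=O
Why: Mukaiyama hydration (hydrogen atom transfer from a metal hydride, O2 capture, reduction of the hydroperoxide) should convert the 1,1-disubstituted alkene into the tertiary C12 alcohol with Markovnikov selectivity while the ketone survives; no stereocentre is formed.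

Step 9
Reactants: 10
Product: 11 (1S,6R,7R)-7-(2-hydroxypropan-2-yl)-1-methylbicyclo[4.3.1]dec-2-en-4-one
Conditions: IBX, DMSO/fluorobenzene, 70 °C
Reagents that add atoms: none
Why: IBX-mediated dehydrogenation of the ketone can only give the C2=C3 enone, because unsaturation at C5–C6 would be a bridgehead alkene (Bredt's rule).

Step 10
Reactants: 11
Product: 14 tricyclic enone (ring A closed; core descriptors 1S,5S,6S,7R), via Mannich base 12 (not isolated), via exo-methylene dienone 13 (not isolated)
Conditions: (CH2O)n, i-Pr2NH·CF3CO2H, THF, 65 °C; then DBU (cat.), 23 °C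
Reagents that add atoms: formaldehyde (as paraformaldehyde), C=O
Why: Formaldehyde and the diisopropylammonium salt give the methyleneiminium ion, which the enol of 11 captures at C5 (Mannich reaction); loss of the amine leaves the C5=C11 dienone 13, the tertiary C12 hydroxyl then adds to C11 (oxa-Michael) and the enol tautomerises to 14. The closest known reaction types are the ammonium trifluoroacetate α-methylenation of ketones and the one-flask Mannich/oxa-Michael annulation of 2-hydroxyaryl ketones with formaldehyde to chromanones. Ring A closes in the 6-endo-trig mode, both carbons of the C5=C11 bond lying inside the new ring. The new stereocentre C5 is set by protonation of the enol on the open exo face (syn to H6), which gives the cis ring A/ring C fusion; since C5 stays epimerisable under DBU, the same isomer is also expected from equilibration, being the one with rings A and B and the cycloheptenone all chair-like. The step needs site selectivity, and the substrate secures it: C5 is the only enolisable carbon of the cross-conjugated enone (C1 quaternary, C6 bridgehead), and the hydroxyl on C7 can reach C11 through a six-membered transition state but C2 only through an eight-membered one.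

Step 11
Reactants: 14
Product: 15 trimethylsilyl enol ether (C3=C4) of the C2-allyl tricyclic ketone (core descriptors 1S,2S,5S,6S,7R)
Conditions: CH2=CHCH2MgBr, CuBr·SMe2 (cat.), Me3SiCl, THF, −78 °C
Reagents that add atoms: allylmagnesium bromide, C=CC[Mg]Br; chlorotrimethylsilane, C[Si](C)(C)Cl
Why: Copper-catalysed conjugate allylation with in situ silylation should deliver the allyl group to C2 from the exo face (the side of the C10 bridge), since the endo face of the enone is covered by rings A and B, and it gives the regiodefined enol ether.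

Step 12
Reactants: 15
Product: 16 C2-allyl C3-(2-methylallyl) tricyclic ketone (core descriptors 1S,2S,3R,5S,6S,7R)
Conditions: MeLi, THF, 0 °C; then 3-bromo-2-methylprop-1-ene, DMPU, −78 → 0 °C
Reagents that add atoms: 3-bromo-2-methylprop-1-ene, C=C(C)CBr
Why: The lithium enolate released regiospecifically from the silyl enol ether is alkylated at C3 on the only open (exo) face, cis to the C2 substituent, and because the endo position at C3 is blocked by ring B this is also the stable configuration of the epimerisable centre (enolate alkylation).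

Step 13
Reactants: 16
Product: 17 keto aldehyde (C2-CH2CHO, C3-acetonyl; core descriptors 1S,2S,3R,5S,6S,7R)
Conditions: O3, CH2Cl2, −78 °C; then PPh3, −78 → 23 °C
Reagents that add atoms: ozone, [O-][O+]=O
Why: Ozonolysis cleaves both terminal alkenes in one operation, turning allyl into the acetaldehyde side chain and 2-methylallyl into the acetonyl group without touching a stereocentre.

Step 14
Reactants: 17
Product: 18 CNP0281755.2 (target; core descriptors 1S,2S,3R,5S,6S,7R, E-enol ester)
Conditions: 3-methylbut-2-enoic acid, DCC, CH2Cl2, 0 °C; then 17, Et3N, DMAP (cat.), 23 °C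
Reagents that add atoms: 3-methylbut-2-enoic acid, CC(C)=CC(=O)O
Why: Enol ester formation by O-acylation of the aldehyde enolate with the anhydride made in the flask; the aldehyde is enolised far more readily than the two ketones, and the E isomer should prevail because the Z isomer would press the acyloxy group against the bulky C2 ring carbon.

**Compound list**

1 | (R)-(−)-carvone | CC1=CC[C@H](CC1=O)C(C)=C | starting material
2 | (S)-4-(2-iodoethyl)-2,2-dimethyl-1,3-dioxolane | CC1(C)OC[C@H](CCI)O1 | starting material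
3 | (2R,5R)-2-{2-[(4S)-2,2-dimethyl-1,3-dioxolan-4-yl]ethyl}-2-methyl-5-(prop-1-en-2-yl)cyclohexan-1-one | O=C1C[C@H](C(C)=C)CC[C@]1(C)CC[C@H]2COC(C)(C)O2 | intermediate
4 | (2R,5R)-2-[(3S)-3,4-dihydroxybutyl]-2-methyl-5-(prop-1-en-2-yl)cyclohexan-1-one | O=C1C[C@H](C(C)=C)CC[C@]1(C)CC[C@H](O)CO | intermediate
5 | (2R,5R)-2-[(3S)-3-hydroxy-4-(tosyloxy)butyl]-2-methyl-5-(prop-1-en-2-yl)cyclohexan-1-one | O=C1C[C@H](C(C)=C)CC[C@]1(C)CC[C@H](O)COS(=O)(=O)c1ccc(C)cc1 | intermediate
6 | (2R,5R)-2-methyl-5-(prop-1-en-2-yl)-2-[(3S)-4-(tosyloxy)-3-(triethylsilyloxy)butyl]cyclohexan-1-one | O=C1C[C@H](C(C)=C)CC[C@]1(C)CC[C@H](O[Si](CC)(CC)CC)COS(=O)(=O)c1ccc(C)cc1 | intermediate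
7 | (1R,4S,6R,7R)-1-methyl-7-(prop-1-en-2-yl)-4-(triethylsilyloxy)bicyclo[4.3.1]decan-10-one | O=C1[C@@]2(C)CC[C@H](O[Si](CC)(CC)CC)C[C@@H]1[C@H](C(C)=C)CC2 | intermediate
8 | (1R,4S,6R,7R)-1-methyl-7-(prop-1-en-2-yl)bicyclo[4.3.1]decan-4-ol | C1[C@@]2(C)CC[C@H](O)C[C@@H]1[C@H](C(C)=C)CC2 | intermediate
9 | (1R,6R,7R)-1-methyl-7-(prop-1-en-2-yl)bicyclo[4.3.1]decan-4-one | C1[C@@]2(C)CCC(=O)C[C@@H]1[C@H](C(C)=C)CC2 | intermediate
10 | (1R,6R,7R)-7-(2-hydroxypropan-2-yl)-1-methylbicyclo[4.3.1]decan-4-one | C1[C@@]2(C)CCC(=O)C[C@@H]1[C@H](C(C)(C)O)CC2 | intermediate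
11 | (1S,6R,7R)-7-(2-hydroxypropan-2-yl)-1-methylbicyclo[4.3.1]dec-2-en-4-one | O=C1C=C[C@@]2(C)CC[C@@H](C(C)(C)O)[C@H](C2)C1 | intermediate
12 | Mannich base: 5-[(diisopropylamino)methyl] derivative of 11 (both C5 epimers) | O=C1C=C[C@@]2(C)CC[C@@H](C(C)(C)O)[C@H](C2)C1CN(C(C)C)C(C)C | intermediate (not isolated)
13 | exo-methylene dienone: 5-methylidene derivative of 11 | O=C1C=C[C@@]2(C)CC[C@@H](C(C)(C)O)[C@H](C2)C1=C | intermediate (not isolated)
14 | tricyclic enone: 11 with the bridge C5–C11H2–O–C12Me2–C7 (ring A) closed; 1S,5S,6S,7R; H5 and H6 cis | O=C1C=C[C@@]2(C)CC[C@@H]3[C@H](C2)[C@H]1COC3(C)C | intermediate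
15 | C4-trimethylsilyl enol ether (C3=C4) of the tricyclic ketone with exo allyl on C2; 1S,2S,5S,6S,7R | C1=C(O[Si](C)(C)C)[C@@H]2COC(C)(C)[C@@H]3CC[C@@](C)(C[C@@H]32)[C@H]1CC=C | intermediate
16 | tricyclic C4 ketone with exo allyl on C2 and exo 2-methylallyl on C3; 1S,2S,3R,5S,6S,7R | C=C(C)C[C@H]1C(=O)[C@@H]2COC(C)(C)[C@@H]3CC[C@@](C)(C[C@@H]32)[C@H]1CC=C | intermediate
17 | tricyclic keto aldehyde: 2-oxoethyl on C2, 2-oxopropyl on C3; 1S,2S,3R,5S,6S,7R | CC(=O)C[C@H]1C(=O)[C@@H]2COC(C)(C)[C@@H]3CC[C@@](C)(C[C@@H]32)[C@H]1CC=O | intermediate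
18 | CNP0281755.2: (E)-enol 3-methylbut-2-enoate of 17; 1S,2S,3R,5S,6S,7R | CC(=O)C[C@H]1C(=O)[C@@H]2COC(C)(C)[C@@H]3CC[C@@](C)(C[C@@H]32)[C@H]1/C=C/OC(=O)C=C(C)C | target

**Totals and risks**

Total step count: 14. Longest linear sequence: 14 steps from 1.

Steps most likely to fail:

Step 5. The seven-membered ring may close too slowly, so that intermolecular alkylation and E2 loss of the tosylate take over. Fallback, from 1 back to 9, closing ring C by an oxidative union of two enolate carbons instead of an alkylation: reductive alkylation of 1 with 4-iodobut-1-ene (Li, NH3) should give the butenyl ketone F1. Tsuji–Wacker oxidation of its monosubstituted alkene (PdCl2, CuCl, O2, DMF/H2O) gives the 1,5-diketone F2. LiN(i-Pr)2 with Me3SiCl present (−78 °C) gives the bis(silyl enol ether) F3. Intramolecular oxidative coupling of the two enol silanes with (NH4)2Ce(NO3)6/NaHCO3 in MeCN gives the bicyclic 1,4-diketone F4. The unhindered C4 ketone is protected selectively (1,2-bis(trimethylsilyloxy)ethane, Me3SiOTf cat.) as the dioxolane F5. Wolff–Kishner reduction of the C10 ketone gives the ketal F6, and PPTS in wet acetone returns 9.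

Step 10. Methylenation may stall at the Mannich base, or the dienone may polymerise before the hindered tertiary hydroxyl adds. Fallback, from 11 back to 14, forming the C5–C11 bond last by a polar C–C closure: 11 is converted into its methoxymethyl ether F7 (MeOCH2Cl, i-Pr2NEt, NaI, 40 °C). Me3SiOTf/i-Pr2NEt (CH2Cl2, −78 → 0 °C) then forms the silyl dienol ether F8 in the flask and ionises the formaldehyde acetal to the alkoxymethyl cation, which C5 captures in an intramolecular Mukaiyama-type addition. Brief DBU treatment equilibrates C5 and gives 14.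

Step 14. E/Z control in the enol acylation may be poor, and the keto aldehyde may undergo intramolecular aldol condensation under the basic conditions. Fallback, from 14 back to 18, with the alkene geometry fixed before the C–O bond is made: CH2=CHMgBr/CuBr·SMe2/Me3SiCl gives the vinyl silyl enol ether F9. MeLi then propargyl bromide gives the propargyl ketone F10. Gold-catalysed alkyne hydration (Ph3PAuNTf2, MeOH/H2O) gives the vinyl diketone F11. Cross-metathesis with vinylboronic acid pinacol ester (second-generation Grubbs catalyst) gives the (E)-alkenyl boronate F12, and KHF2 the potassium (E)-alkenyltrifluoroborate F13. Copper-catalysed oxidative coupling with 3-methylbut-2-enoic acid (Cu(OAc)2, DMAP, 4 Å MS, O2; Chan–Lam-type C–O coupling with retention of geometry) gives 18.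

**Further compounds**

F1 | step 5 | 2-(but-3-enyl)-2-methyl-5-isopropenylcyclohexanone (butenyl cis to isopropenyl) | O=C1C[C@H](C(C)=C)CC[C@]1(C)CCC=C
F2 | step 5 | 2-methyl-2-(3-oxobutyl)-5-isopropenylcyclohexanone (oxobutyl cis to isopropenyl) | O=C1C[C@H](C(C)=C)CC[C@]1(C)CCC(C)=O
F3 | step 5 | bis(trimethylsilyl enol ether) of F2 (ring enol ether towards the CH2, terminal enol ether in the side chain) | C[Si](C)(C)OC1=C[C@H](C(C)=C)CC[C@]1(C)CCC(=C)O[Si](C)(C)C
F4 | step 5 | 1-methyl-7-isopropenylbicyclo[4.3.1]decane-4,10-dione (configuration as in 9) | O=C1[C@@]2(C)CCC(=O)C[C@@H]1[C@H](C(C)=C)CC2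
F5 | step 5 | 4,4-ethylenedioxy ketal of F4 (C10 ketone free) | O=C1[C@@]2(C)CCC3(OCCO3)C[C@@H]1[C@H](C(C)=C)CC2
F6 | step 5 | 4,4-ethylenedioxy ketal of 9 | C1[C@@]2(C)CCC3(OCCO3)C[C@@H]1[C@H](C(C)=C)CC2
F7 | step 10 | methoxymethyl ether of 11 | O=C1C=C[C@@]2(C)CC[C@@H](C(C)(C)OCOC)[C@H](C2)C1
F8 | step 10 | 4-(trimethylsilyloxy)-2,4-diene (silyl dienol ether) of F7 | C1(O[Si](C)(C)C)C=C[C@@]2(C)CC[C@@H](C(C)(C)OCOC)[C@H](C2)C=1
F9 | step 14 | C4-trimethylsilyl enol ether of the tricyclic ketone with exo vinyl on C2 | C1=C(O[Si](C)(C)C)[C@@H]2COC(C)(C)[C@@H]3CC[C@@](C)(C[C@@H]32)[C@H]1C=C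
F10 | step 14 | tricyclic ketone with exo vinyl on C2 and exo propargyl on C3 | C#CC[C@H]1C(=O)[C@@H]2COC(C)(C)[C@@H]3CC[C@@](C)(C[C@@H]32)[C@H]1C=C
F11 | step 14 | tricyclic diketone with exo vinyl on C2 and 2-oxopropyl on C3 | CC(=O)C[C@H]1C(=O)[C@@H]2COC(C)(C)[C@@H]3CC[C@@](C)(C[C@@H]32)[C@H]1C=C
F12 | step 14 | (E)-alkenyl pinacol boronate derived from F11 | CC(=O)C[C@H]1C(=O)[C@@H]2COC(C)(C)[C@@H]3CC[C@@](C)(C[C@@H]32)[C@H]1/C=C/B4OC(C)(C)C(C)(C)O4
F13 | step 14 | potassium (E)-alkenyltrifluoroborate derived from F12 | CC(=O)C[C@H]1C(=O)[C@@H]2COC(C)(C)[C@@H]3CC[C@@](C)(C[C@@H]32)[C@H]1/C=C/[B-](F)(F)F.[K+]
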